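**Assumptions:** the target is isolated as the free guanidine base drawn (the final alkylation gives its HBr salt first). Silyl enyne 3 and (E)-enynol 8 are taken as catalogue compounds. The ligand enantiomer in step 1 is the one that gives the 3R centre.

## Retrosynthetic overview

1. C–S bond: allylic sulfone from allylic bromide 11 and the sulfinate of hypotaurocyamine 13.
2. Chain C(sp2)–C(sp3) bond: B-alkyl Suzuki coupling of E-vinyl iodide 7 with the 9-BBN adduct of E-dienol 9; one E-alkene comes from carboalumination of alkyne 6, the other from enynol 8.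
3. Ring alkene methyl from the enol triflate of ketone 4.
4. Key bond, quaternary carbon to side-chain CH2: the tertiary α-keto radical from bromoketone 2 adds to silyl enyne 3, anti to the neighbouring methyl.
5. The CH(Me) centre comes from Cu-catalysed asymmetric conjugate addition to enone 1. The only ring is bought in 1; there is no ring-forming step.

## Route

**Step 1**
Reactants: 1, 2-methylcyclohex-2-en-1-one
Product: 2, (3R)-2-bromo-2,3-dimethylcyclohexan-1-one (mixture of C2 epimers)
Conditions: Me3Al, CuTC (2 mol %), chiral phosphoramidite (4 mol %), Et2O, –30 °C; then NBS, THF, –78 → 0 °C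
Reagents that add atoms: trimethylaluminium, C[Al](C)C; N-bromosuccinimide, O=C1CCC(=O)N1Br
Why: Cu-catalysed asymmetric conjugate addition sets C3 (R) by catalyst control and gives the C1–C2 aluminium enolate regiospecifically, which NBS brominates at C2; the C2 configuration is irrelevant because that carbon becomes a radical.

**Step 2 (key step)**
Reactants: 2, (3R)-2-bromo-2,3-dimethylcyclohexan-1-one; 3, trimethyl(but-3-en-1-yn-1-yl)silane (4 equiv)
Product: 4, (2S,3R)-2,3-dimethyl-2-[4-(trimethylsilyl)but-3-yn-1-yl]cyclohexan-1-one
Conditions: fac-Ir(ppy)3 (1 mol %), Hantzsch ester (1.5 equiv), MeCN (0.3 M), blue LEDs, 0 °C; chromatography removes the minor C2 epimer and any silylallene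
Reagents that add atoms: none (H from Hantzsch ester)
Why: Proposed new method: SET reduction of the tertiary α-bromoketone gives a planar, electrophilic α-keto radical that adds to the CH2 terminus of the conjugated enyne anti to the pseudoaxial C3 methyl (the same facial bias as alkylation of the corresponding enolate), setting C2 (S) with the two methyls cis; the propargylic radical then takes H from the Hantzsch ester at the carbon remote from silicon to give the alkyne. The closest known reactions are reductive Giese-type additions of α-halo ketones to alkenes and the Keck allylation of tertiary α-bromoketones.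

**Step 3**
Reactants: 4
Product: 5, (5R,6S)-5,6-dimethyl-6-[4-(trimethylsilyl)but-3-yn-1-yl]cyclohex-1-en-1-yl trifluoromethanesulfonate
Conditions: KHMDS, THF, –78 °C; PhNTf2, –78 → 0 °C
Reagents that add atoms: N-phenylbis(trifluoromethanesulfonimide), O=S(=O)(N(c1ccccc1)S(=O)(=O)C(F)(F)F)C(F)(F)F
Why: Enol triflate formation is regiospecific because only the CH2 side of the ketone can enolise (the other α-carbon is quaternary); no stereocentre is touched.

**Step 4**
Reactants: 5
Product: 6, (5R,6S)-6-(but-3-yn-1-yl)-1,5,6-trimethylcyclohex-1-ene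
Conditions: MeMgBr, Fe(acac)3 (5 mol %), THF/NMP, –30 → 0 °C; then MeOH, K2CO3, rt (same pot)
Reagents that add atoms: methylmagnesium bromide, C[Mg]Br
Why: Fe-catalysed Kumada-type coupling of the alkenyl triflate with MeMgBr installs the ring methyl with the alkene fixed at C1=C2; the methanolic K2CO3 quench cleaves the alkynyl C–Si bond to give the terminal alkyne.

**Step 5**
Reactants: 6
Product: 7, (5R,6S)-6-[(3E)-4-iodo-3-methylbut-3-en-1-yl]-1,5,6-trimethylcyclohex-1-ene
Conditions: Me3Al (3 equiv), Cp2ZrCl2 (0.3 equiv), CH2Cl2, 0 °C → rt; then I2, THF, –30 °C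
Reagents that add atoms: trimethylaluminium, C[Al](C)C; iodine, II
Why: Negishi Zr-catalysed carboalumination adds Me–Al syn across the terminal alkyne with Me on the internal carbon, and iodinolysis with retention gives the E-vinyl iodide; the trisubstituted ring alkene is inert.

**Step 6**
Reactants: 8, (2E)-3-methylpent-2-en-4-yn-1-ol
Product: 9, (2E)-3-methylpenta-2,4-dien-1-ol
Conditions: H2 (1 atm), Lindlar catalyst, quinoline, EtOAc, rt, stopped at 1 equiv H2
Reagents that add atoms: none
Why: Lindlar semihydrogenation converts the terminal alkyne to a vinyl group and leaves the E-trisubstituted alkene of the enynol unchanged.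

**Step 7**
Reactants: 7; 9 (1.5 equiv)
Product: 10, (2E,6E)-3,7-dimethyl-9-[(1S,6R)-1,2,6-trimethylcyclohex-2-en-1-yl]nona-2,6-dien-1-ol
Conditions: 9 + 9-BBN (2.1 equiv per 9), THF, 0 °C → rt; then 7, Pd(dppf)Cl2 (5 mol %), AsPh3, Cs2CO3, DMF/H2O, rt
Reagents that add atoms: none (9-BBN supplies only H)
Why: 9-BBN first caps the OH as a borinate and then hydroborates only the monosubstituted vinyl group at its terminal carbon; B-alkyl Suzuki–Miyaura coupling with the vinyl iodide proceeds with retention and gives the E,E-1,5-diene.

**Step 8**
Reactants: 10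
Product: 11, (5R,6S)-6-[(3E,7E)-9-bromo-3,7-dimethylnona-3,7-dien-1-yl]-1,5,6-trimethylcyclohex-1-ene
Conditions: CBr4, PPh3, CH2Cl2, –20 → 0 °C; used crude
Reagents that add atoms: carbon tetrabromide, BrC(Br)(Br)Br
Why: Appel bromination of the primary allylic alcohol is a neutral SN2 process, so there is no allylic transposition and no E/Z erosion at low temperature.

**Step 9**
Reactants: 12, hypotaurine (2-aminoethanesulfinic acid)
Product: 13, hypotaurocyamine (2-guanidinoethanesulfinic acid, zwitterion)
Conditions: 1H-pyrazole-1-carboxamidine·HCl, Na2CO3, H2O, rt, under N2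
Reagents that add atoms: 1H-pyrazole-1-carboxamidine hydrochloride, NC(=N)n1cccn1.Cl
Why: Guanylation by amidine transfer to the primary amine; the sulfinate remains as its salt and is not affected.

**Step 10**
Reactants: 11; 13 (1.5 equiv)
Product: 14, agelasidine C, 1-[2-({(2E,6E)-3,7-dimethyl-9-[(1S,6R)-1,2,6-trimethylcyclohex-2-en-1-yl]nona-2,6-dien-1-yl}sulfonyl)ethyl]guanidine
Conditions: DMF/H2O (9:1), rt; then aqueous NaOH work-up to the free base
Reagents that add atoms: none
Why: Sulfinate S-alkylation (SN2) of the primary allylic bromide forms the sulfone with the E-alkene retained; the guanidinium is protonated and not nucleophilic.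

## Compound list

1 | 2-methylcyclohex-2-en-1-one | CC1=CCCCC1=O | starting material
2 | (3R)-2-bromo-2,3-dimethylcyclohexan-1-one | O=C1CCC[C@@H](C)C1(C)Br | intermediate
3 | trimethyl(but-3-en-1-yn-1-yl)silane | C=CC#C[Si](C)(C)C | starting material
4 | (2S,3R)-2,3-dimethyl-2-[4-(trimethylsilyl)but-3-yn-1-yl]cyclohexan-1-one | O=C1CCC[C@@H](C)[C@]1(C)CCC#C[Si](C)(C)C | intermediate
5 | (5R,6S)-5,6-dimethyl-6-[4-(trimethylsilyl)but-3-yn-1-yl]cyclohex-1-en-1-yl triflate | FC(F)(F)S(=O)(=O)OC1=CCC[C@@H](C)[C@]1(C)CCC#C[Si](C)(C)C | intermediate
6 | (5R,6S)-6-(but-3-yn-1-yl)-1,5,6-trimethylcyclohex-1-ene | CC1=CCC[C@@H](C)[C@]1(C)CCC#C | intermediate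
7 | (5R,6S)-6-[(3E)-4-iodo-3-methylbut-3-en-1-yl]-1,5,6-trimethylcyclohex-1-ene | CC1=CCC[C@@H](C)[C@]1(C)CC/C(C)=C/I | intermediate
8 | (2E)-3-methylpent-2-en-4-yn-1-ol | C#C/C(C)=C/CO | starting material
9 | (2E)-3-methylpenta-2,4-dien-1-ol | C=C/C(C)=C/CO | intermediate
10 | (2E,6E)-3,7-dimethyl-9-[(1S,6R)-1,2,6-trimethylcyclohex-2-en-1-yl]nona-2,6-dien-1-ol | CC1=CCC[C@@H](C)[C@]1(C)CC/C(C)=C/CC/C(C)=C/CO | intermediate
11 | (5R,6S)-6-[(3E,7E)-9-bromo-3,7-dimethylnona-3,7-dien-1-yl]-1,5,6-trimethylcyclohex-1-ene | CC1=CCC[C@@H](C)[C@]1(C)CC/C(C)=C/CC/C(C)=C/CBr | intermediate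
12 | hypotaurine (2-aminoethanesulfinic acid) | NCCS(=O)O | starting material
13 | hypotaurocyamine (2-guanidinoethanesulfinic acid) | NC(=N)NCCS(=O)O | intermediate
14 | agelasidine C | CC1=CCC[C@@H](C)[C@]1(C)CC/C(C)=C/CC/C(C)=C/CS(=O)(=O)CCN=C(N)N | target

## Step count and risks

Total steps: 10. Longest linear sequence: 8 (steps 1, 2, 3, 4, 5, 7, 8, 10).

Steps most likely to fail:

1. **Step 2.** Risks are premature reduction of the α-keto radical, H-transfer to the allenyl terminus (silylallene), enyne telomerisation and only moderate d.r. Fallback: use 2-vinyl-1,3-dioxolane as the acceptor under silane/thiol polarity-reversal radical-chain conditions, which gives a non-stabilised adduct radical with no regiochemical issue. Carry the acetal through steps 3–4, hydrolyse to the aldehyde and convert it to alkyne 6 with the Ohira–Bestmann reagent (+1 step).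
2. **Step 7.** Risks are the regioselectivity of diene hydroboration with the free OH present and a sluggish B-alkyl transfer. Fallback: build the chain iteratively instead. Negishi-couple 7 with the homopropargylzinc reagent from C-silylated 4-bromobut-1-yne, desilylate, then run a second Zr-catalysed carboalumination quenched with paraformaldehyde to reach 10 (+2 steps).
3. **Step 1.** Risks are an ee below about 95 % for this α-substituted enone and a sluggish bromination of the aluminium enolate. Fallback: start from cyclohex-2-enone. Cu/phosphoramidite-catalysed Me2Zn addition with TMSOTf trapping, then MeLi/MeI, gives trans-2,3-dimethylcyclohexanone; bromination under acid (Br2, AcOH) at the more substituted α-carbon then gives 2 (+2 steps).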